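(The data stem from a simulated flask with constants of no real substance, and the scatter is random.)

The ratio of gamma's G to epsilon's at 2.50 min, 3.38 for twice the Q, is what I hand over with this bench, and beside it stands alpha, which reads the same 8 % as epsilon with 4.5 mM of L against 2 mM.

the same everywhere: E 0.010 M

| charge | Q | L | remark | time |
|---|---|---|---|---|
| epsilon | 0.015 M (fed, over 1.2 min) | 2 mM | run made earlier |  |
| alpha | 0.015 M (fed, over 1.2 min) | 4.5 mM | run made earlier |  |
| gamma | 0.030 M (fed, over 1.2 min) | 3 mM | run made earlier |  |
| autumn | 0.0150 M (fed, over 1.2 min) | 3.00 mM |  | 4.0 min |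
| noon | 0.0150 M (fed, over 4.0 min) | 3.00 mM |  | 4.0 min |
| dusk | 0.0150 M (fed, over 12 min) | 3.00 mM |  | 4.0 min |
| midnight | 0.0150 M (fed, over 40 min) | 3.00 mM |  | 4.0 min |

| run | time / min | G / % | E / % |
|---|---|---|---|
| epsilon | 0.667 | 2 | 96 |
| epsilon | 1.33 | 1 | 96 |
| epsilon | 2.00 | 5 | 85 |
| epsilon | 2.50 | 8 | 85 |
| alpha | 0.200 | 2 | 98 |
| alpha | 0.417 | 0 | 94 |
| alpha | 1.00 | 0 | 88 |
| alpha | 2.50 | 8 | 71 |
| gamma | 0.333 | 1 | 95 |
| gamma | 0.833 | 0 | 92 |
| gamma | 1.50 | 11 | 82 |
| gamma | 2.50 | 27 | 56 |

(readings scatter by 2 percentage points)

1. amount of G at the end, in percent of the E charged for autumn, noon, dusk, midnight, in this order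
2. how the row runs (hardly changes / rises all the way / falls all the way / falls, then rises / rises, then falls)

- the analysis behind the earlier runs scatters by 2 percentage points, standard deviation
- percentages count the whole charge, also what has not yet gone in
- "hardly changes" means that all values lie within two and a half points (for a concentration: within two and a half percent of the largest)

Four flasks stand before you, each holding E and L from the start, with Q going in at its own steady rate, and you read them at 4.0 min. I freeze Q on its feed line, since at one Q per G, which I assume, epsilon's G has cost 5.33 % of its Q charge. I then reckon each flask by its exposure, the minutes of full Q charge it has seen: 1.90 min for epsilon and alpha at that reading, and 3.80 min for gamma, counted in the same charge. G per minute of exposure reads 0.0421 min⁻¹ and 0.0711 min⁻¹, with all the scatter of those readings, and a straight line through them meets zero exposure at 0.0132 min⁻¹, the seed yield, the fraction of E turned to G per minute of exposure before any G stands in the flask.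

Exposures at the reading come to 3.40 min, 2.00 min, 0.667 min and 0.200 min for autumn, noon, dusk and midnight, and on the line through the earlier runs autumn's exposure gives me 22.1 % of G. Autumn's exposure is greater than any other, and noon's stands above dusk's and dusk's above midnight's, so I expect the row to fall all the way. The forecast says 16 %, 6 %, 0.8 % and 0.1 %, and that the row falls all the way, reasoning that “Slower feeds mean much less Q present”; my autumn stands higher than its figure, by a factor of 1.38.

    E + L → Z (k = 0.570 L mol⁻¹ s⁻¹)
    E + Q + G → 2 G (k = 95.2 L² mol⁻² s⁻¹)
    E + Q → G (k = 0.0229 L mol⁻¹ s⁻¹)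

The flasks give 19.1 %, 6.93 %, 1.43 % and 0.364 %, and the row falls all the way. In autumn at 1.27 min the autocatalytic path from E + Q + G uses Q at 0.69 of the rate of the path from E + Q. At 4.00 min the path from E + L takes E at 0.24 of the rate of that autocatalytic path. The seed yield times exposure comes to 4.49 % for autumn, which holds 19.1 %. Midnight's 0.364 % over its exposure of 0.200 min reads 0.0182 min⁻¹, beside a seed yield of 0.0132 min⁻¹.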